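**Retrosynthetic overview**
1. The dihydrofuran ring (O11–C11a) is closed last by acid cyclisation of a cis-(3R,4R)-2'-hydroxyisoflavan-4-ol; C6a is set by Ru transfer hydrogenation with dynamic kinetic resolution of the isoflavone, and C11a follows from the obligatory cis ring fusion.
2. The isoflavone C3–C1' bond comes from a Negishi coupling of a linear 3-iodopyranochromone (8) with the fully substituted bromochromene (18).
3. Fragment 8: the ring-A pyran is built first at the bromine-bearing carbon (Heck, then oxa-6π), so it is linear by construction; the γ-pyrone follows by enaminone iodocyclisation.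
4. Fragment 18: a Dakin phenol is propargylated and rearranged (Claisen/6π) into the only free ortho position to give the ring-D pyran; the prenyl group is then introduced by metalation between the two OMOM groups.
5. Ring order: A-pyran → γ-pyrone, and separately D-pyran; then coupling → reduction → dihydrofuran closure.

Assumption: the SMILES is taken literally as the cis-(6aR,11aR) pterocarpan with a linear pyran on ring A (C2/O3), a pyran on ring D at C7/O8, 9-OH and 10-prenyl; bromides 1 and 9 are taken as catalogue compounds (each is otherwise one bromination from the parent resorcinol carbonyl compound).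

**Route**

Step 1
Reactants: 1, 5-bromo-2,4-dihydroxyacetophenone; 2, 2-methylbut-3-en-2-ol
Product: 3, (E)-1-[2,4-dihydroxy-5-(3-hydroxy-3-methylbut-1-en-1-yl)phenyl]ethanone
Conditions: Pd2(dba)3, P(t-Bu)3·HBF4, Cy2NMe, dioxane, 90 °C
Reagents that add atoms: 2-methylbut-3-en-2-ol, C=CC(C)(C)O
Why: Mizoroki–Heck arylation of the terminal alkene at the C–Br carbon fixes the future pyran at C5, so the linear isomer is the only possible outcome.

Step 2
Reactants: 3
Product: 4, 1-(7-hydroxy-2,2-dimethyl-2H-chromen-6-yl)ethanone
Conditions: PPTS (cat.), toluene, 80 °C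
Reagents that add atoms: none
Why: Acid ionisation of the tertiary allylic alcohol gives an o-quinone methide that closes by oxa-6π electrocyclisation onto the only ortho hydroxyl (cyclodehydration); the other OH stays chelated to the acetyl.

Step 3
Reactants: 4; 5, N,N-dimethylformamide dimethyl acetal
Product: 6, (E)-3-(dimethylamino)-1-(7-hydroxy-2,2-dimethyl-2H-chromen-6-yl)prop-2-en-1-one
Conditions: DMF-DMA, toluene, 95 °C
Reagents that add atoms: DMF-DMA, COC(OC)N(C)C
Why: Condensation of the acetyl methyl group with the amide acetal gives the enaminone, the standard chromone precursor.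

Step 4
Reactants: 6; 7, iodine
Product: 8, 7-iodo-2,2-dimethyl-2H,6H-pyrano[3,2-g]chromen-6-one (linear 3-iodopyranochromone)
Conditions: I2, pyridine, CHCl3, rt; aq. Na2S2O3 work-up
Reagents that add atoms: iodine, II
Why: Gammill iodocyclisation: α-iodination of the enaminone, phenol addition and loss of Me2NH give the 3-iodochromone, and the chromene alkene does not add I2 irreversibly.

Step 5
Reactants: 9, 5-bromo-2,4-dihydroxybenzaldehyde; 10, chloromethyl methyl ether
Product: 11, 5-bromo-2,4-bis(methoxymethoxy)benzaldehyde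
Conditions: MOMCl, i-Pr2NEt, DMAP (cat.), CH2Cl2, 0 °C → rt
Reagents that add atoms: MOMCl, COCCl (two equivalents)
Why: O-alkylation gives bis-MOM protection; MOM survives organolithiums and later directs metalation.

Step 6
Reactants: 11; 12, mCPBA
Product: 13, 5-bromo-2,4-bis(methoxymethoxy)phenol
Conditions: mCPBA, NaHCO3, CH2Cl2, 0 °C → rt; then K2CO3, MeOH, rt
Reagents that add atoms: mCPBA, OOC(=O)c1cccc(Cl)c1 (one O retained)
Why: Dakin-type Baeyer–Villiger oxidation: the electron-rich aryl migrates to give the formate, which is methanolysed to the phenol that becomes the ring-D pyran oxygen.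

Step 7
Reactants: 13; 14, 3-chloro-3-methylbut-1-yne
Product: 15, 1-bromo-2,4-bis(methoxymethoxy)-5-[(2-methylbut-3-yn-2-yl)oxy]benzene
Conditions: DBU, CuCl2·2H2O (cat.), MeCN, 0 °C → rt
Reagents that add atoms: 3-chloro-3-methylbut-1-yne, C#CC(C)(C)Cl
Why: Cu-catalysed propargylic substitution O-alkylates the phenol with the tertiary chloride.

Step 8
Reactants: 15
Product: 16, 5-bromo-6,8-bis(methoxymethoxy)-2,2-dimethyl-2H-chromene
Conditions: N,N-diethylaniline, 170 °C
Reagents that add atoms: none
Why: Aryl propargyl Claisen rearrangement, 1,5-H shift and oxa-6π closure; only one ortho position (next to Br) is free, so a single chromene forms.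

Step 9
Reactants: 16; 17, prenyl bromide
Product: 18, 5-bromo-6,8-bis(methoxymethoxy)-2,2-dimethyl-7-(3-methylbut-2-en-1-yl)-2H-chromene
Conditions: LiTMP, THF, −78 °C; CuBr·SMe2 (cat.), prenyl bromide, −78 → 0 °C
Reagents that add atoms: prenyl bromide, CC(C)=CCBr
Why: Directed ortho-metalation at the only aryl C–H, flanked by two OMOM groups, using a lithium amide so the bromide is not exchanged; Cu-assisted SN2 allylation then installs the prenyl group.

Step 10
Reactants: 18; 8
Product: 19, 7-[6,8-bis(methoxymethoxy)-2,2-dimethyl-7-(3-methylbut-2-en-1-yl)-2H-chromen-5-yl]-2,2-dimethyl-2H,6H-pyrano[3,2-g]chromen-6-one (bis-MOM isoflavone)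
Conditions: n-BuLi, THF, −78 °C; ZnCl2, −78 °C → rt; then 8, Pd2(dba)3, SPhos, THF, 55 °C
Reagents that add atoms: none (both partners are the listed reactants)
Why: Br–Li exchange and transmetalation to zinc, then Negishi coupling with a bulky biarylphosphine to couple the di-ortho-substituted arylzinc; zinc avoids the protodeboronation expected of the corresponding boronic acid.

Step 11
Reactants: 19
Product: 20, 7-[6,8-dihydroxy-2,2-dimethyl-7-(3-methylbut-2-en-1-yl)-2H-chromen-5-yl]-2,2-dimethyl-2H,6H-pyrano[3,2-g]chromen-6-one (2',4'-dihydroxyisoflavone)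
Conditions: 3 M aq. HCl, MeOH/THF, 45 °C, under N2
Reagents that add atoms: none
Why: Acetal hydrolysis removes both MOM groups under conditions mild enough to leave the prenyl group and both chromenes intact.

Step 12
Reactants: 20
Product: 21, cis-(3R,4R)-isoflavan-4-ol: (6R,7R)-7-[6,8-dihydroxy-2,2-dimethyl-7-(3-methylbut-2-en-1-yl)-2H-chromen-5-yl]-2,2-dimethyl-7,8-dihydro-2H,6H-pyrano[3,2-g]chromen-6-ol
Conditions: RuCl[(R,R)-TsDPEN](p-cymene) (5 mol %), HCO2H/Et3N (5:2), EtOAc, 40 °C
Reagents that add atoms: none (hydrogen only)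
Why: Noyori–Ikariya asymmetric transfer hydrogenation: Ru–H 1,4-reduction gives the isoflavanone, whose C3 epimerises under Et3N, and ketone reduction with dynamic kinetic resolution by the (R,R) catalyst gives the 4R alcohol with the aryl group cis, which sets C3 as R (the future C6a).

Step 13
Reactants: 21
Product: 22, Lespecyrtin E4, (6aR,11aR)
Conditions: p-TsOH·H2O (10 mol %), CH2Cl2, 0 °C → rt
Reagents that add atoms: none (loss of H2O)
Why: SN1 cyclisation through the p-alkoxybenzylic cation; the 2'-OH can only close a cis-fused dihydrofuran, so C11a (R) is dictated by C6a (R), and the 4'-OH cannot reach C4.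

**Compound list**
1 | 5-bromo-2,4-dihydroxyacetophenone | CC(=O)c1cc(Br)c(O)cc1O | starting material
2 | 2-methylbut-3-en-2-ol | C=CC(C)(C)O | starting material
3 | (E)-1-[2,4-dihydroxy-5-(3-hydroxy-3-methylbut-1-en-1-yl)phenyl]ethanone | CC(=O)c1cc(/C=C/C(C)(C)O)c(O)cc1O | intermediate
4 | 1-(7-hydroxy-2,2-dimethyl-2H-chromen-6-yl)ethanone | CC(=O)c1cc2C=CC(C)(C)Oc2cc1O | intermediate
5 | N,N-dimethylformamide dimethyl acetal | COC(OC)N(C)C | starting material (reagent)
6 | (E)-3-(dimethylamino)-1-(7-hydroxy-2,2-dimethyl-2H-chromen-6-yl)prop-2-en-1-one | CN(C)/C=C/C(=O)c1cc2C=CC(C)(C)Oc2cc1O | intermediate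
7 | iodine | II | starting material (reagent)
8 | 7-iodo-2,2-dimethyl-2H,6H-pyrano[3,2-g]chromen-6-one | O=c1c(I)coc2cc3OC(C)(C)C=Cc3cc12 | intermediate
9 | 5-bromo-2,4-dihydroxybenzaldehyde | O=Cc1cc(Br)c(O)cc1O | starting material
10 | chloromethyl methyl ether | COCCl | starting material (reagent)
11 | 5-bromo-2,4-bis(methoxymethoxy)benzaldehyde | O=Cc1cc(Br)c(OCOC)cc1OCOC | intermediate
12 | m-chloroperoxybenzoic acid | OOC(=O)c1cccc(Cl)c1 | starting material (reagent)
13 | 5-bromo-2,4-bis(methoxymethoxy)phenol | Oc1cc(Br)c(OCOC)cc1OCOC | intermediate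
14 | 3-chloro-3-methylbut-1-yne | C#CC(C)(C)Cl | starting material
15 | 1-bromo-2,4-bis(methoxymethoxy)-5-[(2-methylbut-3-yn-2-yl)oxy]benzene | C#CC(C)(C)Oc1cc(Br)c(OCOC)cc1OCOC | intermediate
16 | 5-bromo-6,8-bis(methoxymethoxy)-2,2-dimethyl-2H-chromene | CC1(C)C=Cc2c(Br)c(OCOC)cc(OCOC)c2O1 | intermediate
17 | prenyl bromide (1-bromo-3-methylbut-2-ene) | CC(C)=CCBr | starting material
18 | 5-bromo-6,8-bis(methoxymethoxy)-2,2-dimethyl-7-(3-methylbut-2-en-1-yl)-2H-chromene | CC(C)=CCc1c(OCOC)c(Br)c2C=CC(C)(C)Oc2c1OCOC | intermediate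
19 | bis-MOM isoflavone | CC(C)=CCc1c(OCOC)c(-c2coc3cc4OC(C)(C)C=Cc4cc3c2=O)c2C=CC(C)(C)Oc2c1OCOC | intermediate
20 | 2',4'-dihydroxyisoflavone | CC(C)=CCc1c(O)c(-c2coc3cc4OC(C)(C)C=Cc4cc3c2=O)c2C=CC(C)(C)Oc2c1O | intermediate
21 | cis-(3R,4R)-isoflavan-4-ol | CC(C)=CCc1c(O)c([C@@H]2COc3cc4OC(C)(C)C=Cc4cc3[C@@H]2O)c2C=CC(C)(C)Oc2c1O | intermediate
22 | Lespecyrtin E4, (6aR,11aR) | CC(C)=CCc1c(O)c2c(c3c1O[C@H]1c4cc5c(cc4OC[C@@H]31)OC(C)(C)C=C5)C=CC(C)(C)O2 | target

**Totals**
Total steps: 13 (steps 1–4 for fragment 8, steps 5–9 for fragment 18, steps 10–13 for assembly).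
Longest linear sequence: 9 steps (9 → 22, steps 5–13).

**Three steps most likely to fail**
1. Step 12 (transfer hydrogenation with dynamic kinetic resolution next to a 2',6'-disubstituted aryl group bearing free phenols; rate, cis selectivity or ee may suffer). Fallback: abandon the catalytic asymmetric step: reduce 20 with NaBH4, cyclise as in step 13 to (±)-22, and separate the enantiomers by preparative chiral-phase chromatography.
2. Step 10 (Negishi coupling of a di-ortho-substituted, electron-rich arylzinc). Fallback: couple before the D-ring pyran exists. Protect phenol 13 as its allyl ether instead of propargylating it, prenylate as in step 9, and couple this mono-ortho-substituted arene by a routine Suzuki reaction. After pterocarpan formation, deallylate with Pd(0), form the 8-O-(1,1-dimethylpropargyl) ether with 9-OH temporarily acetylated, and run the Claisen/6π step into C7, the only free ortho position.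
3. Step 9 (amide-base metalation of an aryl bromide; incomplete deprotonation or halogen scrambling). Fallback: omit step 9 and install the C10 prenyl last on the pterocarpan phenol: form the 9-O-(1,1-dimethylallyl) ether (propargylation, then Lindlar reduction) and rearrange it by aromatic Claisen into C10, the only free ortho position.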